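Everything rests on cutting the dihydropyran ring C of the flavan at O1–C2 and C3–C4. O1 sits on C8a next to C4a, which bears the C4 methylene. Ring A with O1 and C4 is therefore a masked oxadiene (an ortho-quinone methide), and C2–C3 with its phenyl group is simply styrene. A single chiral-acid-catalysed oxa-[4+2] makes both bonds, closes ring C and fixes C2 as (S). The precursor is a 2-(hydroxymethyl)phenol with the 5-OMe and 7-OBn groups in place and, as added design, bromine on the future C8. The bromine blocks the most nucleophilic ring carbon and later serves as the handle for joining the ring D benzofuran.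

Key step: step 5

Remark on ring D: it carries oxygen on C4', C6' and C7a' around the C5' methyl group (a C-methylphloroglucinol pattern), so it is built from 2,4,6-trihydroxy-3-methylbenzaldehyde. A 2,4-dihydroxy-3-methylbenzaldehyde has no oxygen on the carbon that must become C7a' and would put the methyl group on C7'.
Remark on the catalyst: the sense of induction cannot be derived from precedent, so TRIP is used as the enantiomer that first experiments show to deliver the (S) product.
Abbreviations: TRIP = 3,3'-bis(2,4,6-triisopropylphenyl)-1,1'-binaphthyl-2,2'-diyl hydrogen phosphate; SPhos = 2-dicyclohexylphosphino-2',6'-dimethoxybiphenyl.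

Step 1
Reactants: 1 2,4,6-trihydroxybenzaldehyde
Product: 2 4-(benzyloxy)-2,6-dihydroxybenzaldehyde
Conditions: BnBr (1.0 equiv), KHCO3, DMF, 40 °C
Reagents that add atoms: benzyl bromide, BrCc1ccccc1
Why: Williamson etherification under a weak base, in which only the para hydroxyl (the most acidic one and the only one not chelated to the formyl group) should be deprotonated and alkylated.

Step 2
Reactants: 2 4-(benzyloxy)-2,6-dihydroxybenzaldehyde
Product: 3 4-(benzyloxy)-2-hydroxy-6-methoxybenzaldehyde
Conditions: MeI (1.1 equiv), K2CO3 (1.1 equiv), acetone, rt to 40 °C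
Reagents that add atoms: iodomethane, CI
Why: Williamson etherification of one of two equivalent hydroxyls; the hydroxyl that remains is locked in a strong hydrogen bond to the aldehyde, which should stop the reaction at the monomethyl ether.

Step 3
Reactants: 3 4-(benzyloxy)-2-hydroxy-6-methoxybenzaldehyde
Product: 4 4-(benzyloxy)-3-bromo-2-hydroxy-6-methoxybenzaldehyde
Conditions: NBS (1.0 equiv), CH2Cl2, −10 °C, dark
Reagents that add atoms: N-bromosuccinimide, O=C1CCC(=O)N1Br
Why: Electrophilic aromatic bromination; in 2-hydroxy-4,6-dialkoxyaryl carbonyl compounds the carbon ortho to the free phenol and para to the methoxy group (C3) is the usual site of monohalogenation, while C5 is squeezed between two ethers.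

Step 4
Reactants: 4 4-(benzyloxy)-3-bromo-2-hydroxy-6-methoxybenzaldehyde
Product: 5 5-(benzyloxy)-6-bromo-2-(hydroxymethyl)-3-methoxyphenol
Conditions: NaBH4, THF/MeOH, 0 °C; pH 7 buffer work-up, used without chromatography on silica
Reagents that add atoms: none
Why: Borohydride reduction of the aldehyde leaves the aryl bromide and both ethers alone, and the cold, neutral work-up should protect the acid-labile salicyl alcohol.

Step 5
Reactants: 5 5-(benzyloxy)-6-bromo-2-(hydroxymethyl)-3-methoxyphenol; 6 styrene
Product: 8 (S)-7-(benzyloxy)-8-bromo-5-methoxy-2-phenylchroman, via o-quinone methide 7 (not isolated)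
Conditions: TRIP (10 mol%, enantiomer as required for (S)-8), styrene (10 equiv), 5 Å MS, toluene, 0 °C, 5 added over 10 h
Reagents that add atoms: none
Why: Proposed new method: protonation of the CH2OH group by the phosphoric acid and departure of water, pushed by the ortho methoxy and para benzyloxy donors, unmasks o-quinone methide 7, which stays attached to the chiral phosphate through its carbonyl oxygen; the terminal carbon of styrene then bonds to the exocyclic methylene (C3–C4) while that oxygen captures the developing benzylic cation (O1–C2), an asynchronous inverse-demand oxa-[4+2] driven by rearomatisation of ring A. The closest known reaction types are the chiral phosphoric acid-catalysed cycloaddition of aryl-substituted o-quinone methides (from o-hydroxybenzyl alcohols) with hydroxystyrenes and the racemic thermal trapping of the parent o-quinone methide by styrene; new here is a quinone methide with a bare methylene terminus paired with a styrene that offers the catalyst no hydrogen-bond handle. Ring C closes as a six-membered ring by intermolecular [4+2] cycloaddition, both new bonds arising in one event. C2 is the only new stereocentre, and its (S) configuration has to come from the catalyst pocket, whose 3,3'-aryl walls should leave one face of bound 7 open and only one orientation of the styrene phenyl group free of clashes; the bromine beside the carbonyl oxygen reduces the number of ways in which 7 can sit in that pocket. The phenyl group ends up on C2 because styrene is nucleophilic at CH2 and stabilises positive charge at its benzylic carbon; no para-quinone methide can form because the para oxygen carries a benzyl group instead of a proton; and the required preference for styrene over Friedel–Crafts self-alkylation is served by the bromine, which occupies and deactivates the most nucleophilic ring position, helped by excess styrene and slow addition of 5.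

Step 6
Reactants: 9 2,4,6-trihydroxy-3-methylbenzaldehyde
Product: 10 4,6-bis(benzyloxy)-2-hydroxy-3-methylbenzaldehyde
Conditions: BnBr (2.1 equiv), K2CO3, DMF, rt
Reagents that add atoms: benzyl bromide, BrCc1ccccc1
Why: Williamson etherification; the hydroxyl between the formyl and methyl groups is the least acidic, the most hindered and the most firmly chelated, so two equivalents of halide should go to O4 and O6.

Step 7
Reactants: 10 4,6-bis(benzyloxy)-2-hydroxy-3-methylbenzaldehyde
Product: 11 4,6-bis(benzyloxy)-2-methoxy-3-methylbenzaldehyde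
Conditions: MeI (excess), K2CO3, DMF, 50 °C
Reagents that add atoms: iodomethane, CI
Why: Williamson etherification of the single remaining phenol, forced with excess of the small electrophile in a dipolar solvent.

Step 8
Reactants: 11 4,6-bis(benzyloxy)-2-methoxy-3-methylbenzaldehyde
Product: 12 4-(benzyloxy)-6-hydroxy-2-methoxy-3-methylbenzaldehyde
Conditions: MgBr2·OEt2 (2 equiv), toluene/Et2O, 80 °C; then 1 M HCl
Reagents that add atoms: none
Why: Chelation-controlled ether cleavage; magnesium bound between the aldehyde oxygen and an ortho ether oxygen activates only ortho ethers, and bromide removes a benzyl group far more readily than a methyl group under this mild Lewis acid, so the para benzyl and the methyl ether should survive.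

Step 9
Reactants: 12 4-(benzyloxy)-6-hydroxy-2-methoxy-3-methylbenzaldehyde
Product: 13 5-(benzyloxy)-2-(2,2-dibromoethenyl)-3-methoxy-4-methylphenol
Conditions: CBr4, PPh3, Zn dust (3 equiv each), CH2Cl2, rt; then 12, 0 °C to rt
Reagents that add atoms: carbon tetrabromide, BrC(Br)(Br)Br
Why: Ramirez (Corey–Fuchs) dibromo-olefination; the zinc variant forms the ylide without Ph3PBr2, so the free phenol has no phosphorus electrophile to react with.

Step 10
Reactants: 13 5-(benzyloxy)-2-(2,2-dibromoethenyl)-3-methoxy-4-methylphenol
Product: 14 6-(benzyloxy)-2-bromo-4-methoxy-5-methylbenzofuran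
Conditions: CuI (5 mol%), K3PO4, THF, 80 °C
Reagents that add atoms: none
Why: Intramolecular Ullmann-type C–O coupling of a 2-(gem-dibromovinyl)phenol, a known entry to 2-bromobenzofurans in which only the bromine within reach of the phenoxide is displaced.

Step 11
Reactants: 8 (S)-7-(benzyloxy)-8-bromo-5-methoxy-2-phenylchroman; 14 6-(benzyloxy)-2-bromo-4-methoxy-5-methylbenzofuran
Product: 17 (S)-7-(benzyloxy)-8-[6-(benzyloxy)-4-methoxy-5-methylbenzofuran-2-yl]-5-methoxy-2-phenylchroman, via aryllithium 15 (not isolated), via arylzinc chloride 16 (not isolated)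
Conditions: 8, n-BuLi (1.0 equiv), THF, −78 °C; ZnCl2, −78 °C to rt; then 14, Pd(OAc)2 (2 mol%), SPhos (4 mol%), 50 °C
Reagents that add atoms: n-butyllithium, [Li]CCCC (lithium, kept only in 15); zinc chloride, Cl[Zn]Cl (zinc and chlorine, kept only in 16)
Why: Bromine–lithium exchange outruns deprotonation at −78 °C, zinc gives a non-basic aryl nucleophile, and Negishi coupling with an electron-rich biarylphosphine is a standard answer to doubly ortho-substituted partners, the five-membered heteroaryl bromide adding little bulk and C2 staying untouched.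

Step 12
Reactants: 17 (S)-7-(benzyloxy)-8-[6-(benzyloxy)-4-methoxy-5-methylbenzofuran-2-yl]-5-methoxy-2-phenylchroman
Product: 18 (S)-8-(6-hydroxy-4-methoxy-5-methylbenzofuran-2-yl)-5-methoxy-2-phenylchroman-7-ol
Conditions: H2 (1 atm), Pd/C (10 wt%), EtOAc/MeOH, rt, stopped after uptake of two equivalents
Reagents that add atoms: none
Why: Catalytic hydrogenolysis of both aryl benzyl ethers; the ring C2–O1 bond and the furan C2'=C3' bond react much more slowly at ambient pressure and temperature, so the skeleton and the (S) centre should be preserved.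

Compound list
1 | 2,4,6-trihydroxybenzaldehyde | O=Cc1c(O)cc(O)cc1O | starting material
2 | 4-(benzyloxy)-2,6-dihydroxybenzaldehyde | O=Cc1c(O)cc(OCc2ccccc2)cc1O | intermediate
3 | 4-(benzyloxy)-2-hydroxy-6-methoxybenzaldehyde | COc1cc(OCc2ccccc2)cc(O)c1C=O | intermediate
4 | 4-(benzyloxy)-3-bromo-2-hydroxy-6-methoxybenzaldehyde | COc1cc(OCc2ccccc2)c(Br)c(O)c1C=O | intermediate
5 | 5-(benzyloxy)-6-bromo-2-(hydroxymethyl)-3-methoxyphenol | COc1cc(OCc2ccccc2)c(Br)c(O)c1CO | intermediate
6 | styrene | C=Cc1ccccc1 | starting material
7 | 3-(benzyloxy)-2-bromo-5-methoxy-6-methylidenecyclohexa-2,4-dien-1-one (o-quinone methide, not isolated) | C=C1C(OC)=CC(OCc2ccccc2)=C(Br)C1=O | intermediate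
8 | (S)-7-(benzyloxy)-8-bromo-5-methoxy-2-phenylchroman | COc1cc(OCc2ccccc2)c(Br)c2c1CC[C@@H](c1ccccc1)O2 | intermediate
9 | 2,4,6-trihydroxy-3-methylbenzaldehyde | Cc1c(O)cc(O)c(C=O)c1O | starting material
10 | 4,6-bis(benzyloxy)-2-hydroxy-3-methylbenzaldehyde | Cc1c(O)c(C=O)c(OCc2ccccc2)cc1OCc1ccccc1 | intermediate
11 | 4,6-bis(benzyloxy)-2-methoxy-3-methylbenzaldehyde | COc1c(C)c(OCc2ccccc2)cc(OCc2ccccc2)c1C=O | intermediate
12 | 4-(benzyloxy)-6-hydroxy-2-methoxy-3-methylbenzaldehyde | COc1c(C)c(OCc2ccccc2)cc(O)c1C=O | intermediate
13 | 5-(benzyloxy)-2-(2,2-dibromoethenyl)-3-methoxy-4-methylphenol | COc1c(C)c(OCc2ccccc2)cc(O)c1C=C(Br)Br | intermediate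
14 | 6-(benzyloxy)-2-bromo-4-methoxy-5-methylbenzofuran | COc1c(C)c(OCc2ccccc2)cc2oc(Br)cc12 | intermediate
15 | [(S)-7-(benzyloxy)-5-methoxy-2-phenylchroman-8-yl]lithium (not isolated) | COc1cc(OCc2ccccc2)c([Li])c2c1CC[C@@H](c1ccccc1)O2 | intermediate
16 | [(S)-7-(benzyloxy)-5-methoxy-2-phenylchroman-8-yl]zinc chloride (not isolated) | COc1cc(OCc2ccccc2)c([Zn]Cl)c2c1CC[C@@H](c1ccccc1)O2 | intermediate
17 | (S)-7-(benzyloxy)-8-[6-(benzyloxy)-4-methoxy-5-methylbenzofuran-2-yl]-5-methoxy-2-phenylchroman | COc1cc(OCc2ccccc2)c(-c2cc3c(OC)c(C)c(OCc4ccccc4)cc3o2)c2c1CC[C@@H](c1ccccc1)O2 | intermediate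
18 | (S)-8-(6-hydroxy-4-methoxy-5-methylbenzofuran-2-yl)-5-methoxy-2-phenylchroman-7-ol | COc1cc(O)c(-c2cc3c(OC)c(C)c(O)cc3o2)c2c1CC[C@@H](c1ccccc1)O2 | target

Total step count: 12.
Longest linear sequence: 7 steps (steps 1–5, 11, 12). The ring D branch (steps 6–10, 11, 12) is equally long.

Steps most likely to fail

Step 5. The quinone methide may be consumed by self-alkylation or oligomerisation before styrene intercepts it, or the phosphate may discriminate poorly between the two faces.
- The fallback uses known chemistry, sets out from 4 and comes back at 8.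
- Wittig olefination of 4 with (benzoylmethylene)triphenylphosphorane in toluene should give (E)-3-[4-(benzyloxy)-3-bromo-2-hydroxy-6-methoxyphenyl]-1-phenylprop-2-en-1-one F1.
- Hydrogenation of the alkene alone over RhCl(PPh3)3 (H2, toluene/EtOH) gives 3-[4-(benzyloxy)-3-bromo-2-hydroxy-6-methoxyphenyl]-1-phenylpropan-1-one F2.
- Corey–Bakshi–Shibata reduction with (S)-2-methyl-CBS-oxazaborolidine and BH3·SMe2 gives (R)-3-(benzyloxy)-2-bromo-6-(3-hydroxy-3-phenylpropyl)-5-methoxyphenol F3.
- Intramolecular Mitsunobu etherification (PPh3, DIAD, THF, 0 °C) lets the phenol oxygen displace the activated carbinol with inversion. This closes ring C and gives (S)-configured 8.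

Step 8. The methyl ether or the para benzyl ether may be lost together with the ortho benzyl ether, and any regiochemical leakage from step 6 would surface here.
- The fallback replaces chelation-controlled cleavage by orthogonal protection, sets out from 9 and comes back at 12.
- One equivalent of benzyl bromide with KHCO3 in DMF etherifies only the para hydroxyl to give 4-(benzyloxy)-2,6-dihydroxy-3-methylbenzaldehyde F4.
- Allyl bromide and K2CO3 then take the less hindered chelated hydroxyl to give 6-(allyloxy)-4-(benzyloxy)-2-hydroxy-3-methylbenzaldehyde F5.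
- MeI and K2CO3 give 6-(allyloxy)-4-(benzyloxy)-2-methoxy-3-methylbenzaldehyde F6.
- Pd(PPh3)4 with morpholine in THF transfers the allyl group alone to the amine and releases 12.

Step 11. The aryllithium may be protonated or may metalate the neighbouring benzylic CH2, transmetalation at the doubly flanked carbon may be slow, or the electron-rich bromobenzofuran may decompose.
- The fallback builds the furan ring on the flavan instead of coupling a finished benzofuran. It sets out from 8 and 12, bypasses steps 9 and 10, and comes back at 17.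
- Aryllithium 15 is quenched with CO2 to give (S)-7-(benzyloxy)-5-methoxy-2-phenylchroman-8-carboxylic acid F7.
- (COCl)2 with catalytic DMF converts F7 into (S)-7-(benzyloxy)-5-methoxy-2-phenylchroman-8-carbonyl chloride F8.
- In parallel, 12 is reduced with NaBH4 to 5-(benzyloxy)-2-(hydroxymethyl)-3-methoxy-4-methylphenol F9.
- PPh3·HBr in refluxing MeCN turns F9 into [4-(benzyloxy)-6-hydroxy-2-methoxy-3-methylbenzyl]triphenylphosphonium bromide F10.
- F8 acylates the phenol of F10 (Et3N, CH2Cl2) to give {4-(benzyloxy)-6-[(S)-7-(benzyloxy)-5-methoxy-2-phenylchroman-8-carbonyloxy]-2-methoxy-3-methylbenzyl}triphenylphosphonium bromide F11.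
- More Et3N in refluxing toluene triggers the intramolecular Wittig reaction on the ester carbonyl, which gives 17.

Further compounds
F1 | step 5 | (E)-3-[4-(benzyloxy)-3-bromo-2-hydroxy-6-methoxyphenyl]-1-phenylprop-2-en-1-one | COc1cc(OCc2ccccc2)c(Br)c(O)c1/C=C/C(=O)c1ccccc1
F2 | step 5 | 3-[4-(benzyloxy)-3-bromo-2-hydroxy-6-methoxyphenyl]-1-phenylpropan-1-one | COc1cc(OCc2ccccc2)c(Br)c(O)c1CCC(=O)c1ccccc1
F3 | step 5 | (R)-3-(benzyloxy)-2-bromo-6-(3-hydroxy-3-phenylpropyl)-5-methoxyphenol | COc1cc(OCc2ccccc2)c(Br)c(O)c1CC[C@@H](O)c1ccccc1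
F4 | step 8 | 4-(benzyloxy)-2,6-dihydroxy-3-methylbenzaldehyde | Cc1c(O)c(C=O)c(O)cc1OCc1ccccc1
F5 | step 8 | 6-(allyloxy)-4-(benzyloxy)-2-hydroxy-3-methylbenzaldehyde | C=CCOc1cc(OCc2ccccc2)c(C)c(O)c1C=O
F6 | step 8 | 6-(allyloxy)-4-(benzyloxy)-2-methoxy-3-methylbenzaldehyde | C=CCOc1cc(OCc2ccccc2)c(C)c(OC)c1C=O
F7 | step 11 | (S)-7-(benzyloxy)-5-methoxy-2-phenylchroman-8-carboxylic acid | COc1cc(OCc2ccccc2)c(C(=O)O)c2c1CC[C@@H](c1ccccc1)O2
F8 | step 11 | (S)-7-(benzyloxy)-5-methoxy-2-phenylchroman-8-carbonyl chloride | COc1cc(OCc2ccccc2)c(C(=O)Cl)c2c1CC[C@@H](c1ccccc1)O2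
F9 | step 11 | 5-(benzyloxy)-2-(hydroxymethyl)-3-methoxy-4-methylphenol | COc1c(C)c(OCc2ccccc2)cc(O)c1CO
F10 | step 11 | [4-(benzyloxy)-6-hydroxy-2-methoxy-3-methylbenzyl]triphenylphosphonium bromide | COc1c(C)c(OCc2ccccc2)cc(O)c1C[P+](c1ccccc1)(c1ccccc1)c1ccccc1.[Br-]
F11 | step 11 | {4-(benzyloxy)-6-[(S)-7-(benzyloxy)-5-methoxy-2-phenylchroman-8-carbonyloxy]-2-methoxy-3-methylbenzyl}triphenylphosphonium bromide | COc1cc(OCc2ccccc2)c(C(=O)Oc2cc(OCc3ccccc3)c(C)c(OC)c2C[P+](c2ccccc2)(c2ccccc2)c2ccccc2)c2c1CC[C@@H](c1ccccc1)O2.[Br-]
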